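**Plan**

- Cuts (caryophyllane numbers; C13 = pyran CH2, C1' = CH–isobutyl, C3' = oxygen-bearing sp2 carbon of the syncarpic ring): the 3Z-en-5-ol is taken back to the 4,5-epoxide; the dihydropyran (ring C) is then cut at C13–C8 and at O–C3', leaving the nor-ketone kobusone and a syncarpic unit that carries C13 as a nucleophile.
- Feature used: ring C is a cyclic vinylogous ester. Its O–C3' bond ends on the β-carbon of the enone of the mirror-symmetric syncarpic ring (ring D), and C13 lies two bonds from that ring. One helper carbonyl carbon placed between C13 and the second enol oxygen of ring D therefore gives an enol δ-lactone (temporary ring E) in which C13 is an enolisable α-carbon and C3' a vinylogous anhydride carbon.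
- Forward: ring D from phloroacetophenone; ring E by carbene-catalysed annulation of syncarpic acid with an enal; rings A and B (cyclobutane and nine-membered ring) from (−)-caryophyllene oxide by ozonolysis; an aldol/ring-switch cascade joins the halves, closes ring C and opens ring E; the helper carbon leaves as CO2; the epoxide is isomerised last.
- Stereochemistry: C1, C9 and C5 come from caryophyllene oxide; C1' from the chiral carbene catalyst; spiro C8 from face-selective addition to the ketone; the 3Z alkene from syn-elimination within the ring.

Key step: step 6

Remark: the antipode of the triazolium salt is assumed to be the one that gives lactone 6 as 4R. In lactone 6 (chromene numbers) C3 becomes C13, C4 becomes C1', C8a becomes C3' and C2 is the helper carbon.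

**Step 1**
Reactants: 1 2,4,6-trihydroxyacetophenone
Product: 2 acetylsyncarpic acid
Conditions: NaOMe, MeI, MeOH, reflux; then aq. HCl
Reagents that add atoms: iodomethane, CI
Why: Dearomative exhaustive C-methylation of the acylphloroglucinol, in which each ring C–H is alkylated twice through the phenolate/enolate and the reaction should stop when no ring hydrogen is left.

**Step 2**
Reactants: 2 acetylsyncarpic acid
Product: 3 syncarpic acid
Conditions: 6 M aq. HCl, reflux
Reagents that add atoms: none
Why: Acid-mediated retro-Claisen deacetylation (hydration of the side-chain carbonyl and C–C cleavage toward the stabilised triketone enol) should remove the acetyl group, and the gem-dimethyl carbons offer no other reaction path.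

**Step 3**
Reactants: 4 3-methylbutanal
Product: 5 (E)-5-methylhex-2-enal
Conditions: Ph3P=CHCHO, toluene, 80 °C (aldehyde in excess)
Reagents that add atoms: (triphenylphosphoranylidene)acetaldehyde, O=CC=P(c1ccccc1)(c1ccccc1)c1ccccc1
Why: Wittig reaction of a stabilised formyl ylide should give the E enal, and the excess of 4 suppresses a second homologation.

**Step 4**
Reactants: 3 syncarpic acid; 5 (E)-5-methylhex-2-enal
Product: 6 (4R)-enol δ-lactone
Conditions: aminoindanol-derived N-mesityl triazolium chloride (10 mol %), DBU (20 mol %), 3,3',5,5'-tetra-tert-butyldiphenoquinone (1.1 equiv), THF, rt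
Reagents that add atoms: none
Why: Oxidative N-heterocyclic carbene catalysis turns the enal into an α,β-unsaturated acyl azolium, to which the triketone enol adds at the β-carbon (Michael addition) before O-acylation closes the lactone and frees the carbene; the chiral catalyst shields one face of the acyl azolium and so sets C4, and the two enol oxygens of the symmetric triketone are equivalent, so only one lactone can form.

**Step 5**
Reactants: 7 (−)-caryophyllene oxide
Product: 9 kobusone, via ozonide 8 (not isolated)
Conditions: O3, CH2Cl2, −78 °C; then Me2S, −78 °C → rt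
Reagents that add atoms: ozone, [O-][O+]=O
Why: Ozonolysis (1,3-dipolar cycloaddition, cycloreversion, recombination to the ozonide, reductive work-up) should cleave the only C=C bond, while the trisubstituted epoxide is inert to ozone and sees no acid; no stereocentre is touched.

**Step 6**
Reactants: 6 (4R)-enol δ-lactone; 9 kobusone
Product: 12 spiro dihydropyran 13-carboxylic acid, via lithium enolate 10 (not isolated), via lithium aldolate 11 (not isolated)
Conditions: LDA, THF, −78 °C; then 9, −78 °C → rt; then cold dilute HCl to pH 4
Reagents that add atoms: none
Why: Proposed new method: LDA removes a C3 proton of 6 (α to the lactone carbonyl), the lithium enolate 10 adds to the C8 ketone of 9 (aldol addition), and the tertiary alkoxide of 11 then adds to C8a of its own lactone, the β-carbon of a vinylogous anhydride, and expels the lactone oxygen as a carboxylate, so that ring E opens as ring C closes and the reversible aldol step is drained by an irreversible alkoxide-to-carboxylate transfer. The closest known reaction types are the tandem aldol–lactonisation of activated-ester enolates with ketones (β-lactone synthesis) and the addition–elimination of alkoxides at the β-carbon of β-acyloxy or β-alkoxy enones. Ring C closes in a 6-endo-trig addition–elimination: the alkoxide reaches C8a across the boat form of the lactone through a 2,6-dioxabicyclo[2.2.2]octane-type tetrahedral intermediate, which should collapse toward the better leaving group. The spiro centre C8 is set in the aldol step by attack on the Si face of the ketone, through a staggered arrangement in which the ring bond C9–C1 is anti to the incoming enolate, the cyclobutane methylene C10 lies next to the carbonyl oxygen and only H9 flanks the trajectory; C13 is set trans to the isobutyl group on ring E (cis on ring C) and is erased in step 7, and C1' is carried over from 6. The step needs closure at C8a to win over four-ring attack on the lactone carbonyl, which ring strain favours and which stays correctable because a β-lactone would keep its triketonate leaving group tethered; it also needs addition to outrun proton transfer from C7 and C9 of the ketone, which the low temperature and the modest basicity of an ester enolate should secure.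

**Step 7**
Reactants: 12 spiro dihydropyran 13-carboxylic acid
Product: 14 4,5-epoxide of the target skeleton, via thiohydroxamate ester 13 (not isolated)
Conditions: 2,2'-dithiobis(pyridine N-oxide), PBu3, THF, 0 °C, dark; then t-BuSH, hν (tungsten lamp), rt
Reagents that add atoms: none
Why: Barton decarboxylation, in which the ester 13 is made by a neutral redox condensation so that no base can trigger β-elimination of the vinylogous carboxylate at C8, and the C13 radical formed on photolysis should abstract hydrogen from the thiol faster than it can fragment; the C13 stereocentre disappears and all others are untouched.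

**Step 8**
Reactants: 14 4,5-epoxide of the target skeleton
Product: 15 Tomentodione O
Conditions: LiTMP (from TMPH and n-BuLi), Et2AlCl, toluene, 0 °C → rt; then aq. potassium sodium tartrate
Reagents that add atoms: none
Why: Epoxide-to-allylic-alcohol isomerisation by an aluminium amide, in which aluminium binds the epoxide oxygen and the amide nitrogen removes, in a cyclic syn-elimination, a proton from the C3 methylene (the group on C4 cis to H5) in preference to the C4 methyl group; the C3 hydrogen on the H5 side is the less hindered and the better aligned with the breaking C4–O bond, its loss folds C2 toward C5 and should give the Z alkene, the C5–O bond is not broken (5R retained), and ring D has no enolisable hydrogen.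

**Compound list**

1 | 2,4,6-trihydroxyacetophenone | CC(=O)c1c(O)cc(O)cc1O | starting material
2 | acetylsyncarpic acid, 2-acetyl-3-hydroxy-4,4,6,6-tetramethylcyclohex-2-ene-1,5-dione | CC(=O)C1=C(O)C(C)(C)C(=O)C(C)(C)C1=O | intermediate
3 | syncarpic acid, enol form 5-hydroxy-2,2,6,6-tetramethylcyclohex-4-ene-1,3-dione | CC1(C)C(=O)C=C(O)C(C)(C)C1=O | intermediate
4 | 3-methylbutanal | CC(C)CC=O | starting material
5 | (E)-5-methylhex-2-enal | CC(C)C/C=C/C=O | intermediate
6 | (4R)-6,6,8,8-tetramethyl-4-(2-methylpropyl)-3,4-dihydro-2H-chromene-2,5,7(6H,8H)-trione (enol δ-lactone) | O=C1C[C@@H](CC(C)C)C2=C(O1)C(C)(C)C(=O)C(C)(C)C2=O | intermediate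
7 | (−)-caryophyllene oxide, (1R,4R,5R,9S)-4,5-epoxycaryophyll-8(13)-ene | C[C@@]12CC[C@@H]3[C@H](CC3(C)C)C(=C)CC[C@H]1O2 | starting material
8 | ozonide of 7: spiro-1,2,4-trioxolane at C8/C13, either configuration at the trioxolane spiro carbon | C[C@@]12CC[C@@H]3[C@H](CC3(C)C)C4(CC[C@H]1O2)OCOO4 | intermediate
9 | kobusone, (1R,4R,5R,9S)-4,5-epoxy-13-norcaryophyllan-8-one | C[C@@]12CC[C@@H]3[C@H](CC3(C)C)C(=O)CC[C@H]1O2 | intermediate
10 | lithium enolate of 6 (C2–OLi, C2=C3; 4R) | [Li]OC1=C[C@@H](CC(C)C)C2=C(O1)C(C)(C)C(=O)C(C)(C)C2=O | intermediate
11 | lithium aldolate: lactone 6 bonded through C3 (3S, trans to isobutyl; 4R) to C8 of 9 (C8–OLi; spiro-centre geometry of 15, CIP label 8R here) | C[C@@]12CC[C@@H]3[C@H](CC3(C)C)[C@](O[Li])(CC[C@H]1O2)[C@H]4C(=O)OC5=C([C@@H]4CC(C)C)C(=O)C(C)(C)C(=O)C5(C)C | intermediate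
12 | spiro dihydropyran 13-carboxylic acid: 14 with CO2H on C13 (13S, cis to isobutyl on ring C; C8 geometry of 15, CIP label 8R because the carboxyl raises the rank of C13; 1R,4R,5R,9S,1'R) | C[C@@]12CC[C@@H]3[C@H](CC3(C)C)[C@]4(CC[C@H]1O2)[C@@H](C(=O)O)[C@@H](CC(C)C)C1=C(O4)C(C)(C)C(=O)C(C)(C)C1=O | intermediate
13 | thiohydroxamate ester of 12 (2-thioxopyridin-1(2H)-yl ester) | C[C@@]12CC[C@@H]3[C@H](CC3(C)C)[C@]4(CC[C@H]1O2)[C@@H](C(=O)ON5C=CC=CC5=S)[C@@H](CC(C)C)C1=C(O4)C(C)(C)C(=O)C(C)(C)C1=O | intermediate
14 | 4,5-epoxide of the target skeleton, (1R,4R,5R,8S,9S,1'R): 4,5-epoxycaryophyllane spiro-fused at C8 to the dihydropyran that carries isobutyl at C1' and is fused to ring D | C[C@@]12CC[C@@H]3[C@H](CC3(C)C)[C@]4(CC[C@H]1O2)C[C@@H](CC(C)C)C1=C(O4)C(C)(C)C(=O)C(C)(C)C1=O | intermediate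
15 | Tomentodione O, (1R,3Z,5R,8S,9S,1'R) | C/C1=C/C[C@@H]2[C@H](CC2(C)C)[C@]2(CC[C@H]1O)C[C@@H](CC(C)C)C1=C(O2)C(C)(C)C(=O)C(C)(C)C1=O | target

**Step count and risks**

Total step count: 8. Longest linear sequence: 6 steps (steps 1, 2, 4, 6, 7, 8 from 2,4,6-trihydroxyacetophenone); the terpene branch is 4 steps (5, 6, 7, 8).

Steps most likely to fail:

Step 6. What may go wrong: four-ring closure of the aldolate onto the lactone carbonyl, opening of the enolate to a tethered ketene, proton transfer from the ketone in place of addition, a ring switch too slow to compete with retro-aldol cleavage, or attack on the Re face of the ketone. Fallback (known chemistry, the biomimetic disconnection): it sets out from syncarpic acid 3, 3-methylbutanal 4 and caryophyllene oxide 7. Knoevenagel condensation of 3 with 4 (cat. L-proline, toluene, 80 °C, no acid) generates the alkylidene triketone F1 in the presence of 7; F1 then adds as a 1-oxadiene to the exocyclic C8=C13 bond of 7 in an inverse-demand hetero-Diels–Alder reaction. The adduct with the C8 and C1' configurations of 14 would be separated from its C1' epimer by chromatography. The route is rejoined at 14, and steps 4 to 7 are then not needed.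

Step 8. What may go wrong: proton abstraction from the C4 methyl group (exocyclic alkene), syn-elimination through the conformer that leads to the E alkene, or Lewis-acid ionisation of the tertiary C8–O bond. Fallback (sets out from 14, returns at 15): LiNEt2 (Et2O, 0 °C → rt), which removes a methyl proton, should give the 4(12)-methylene 5R-alcohol F2. Dess–Martin oxidation gives the 4(12)-methylene 5-ketone F3. RhCl3·3H2O (EtOH, 70 °C) or DBU moves the double bond into conjugation inside the ring and should give the (3Z)-3-en-5-one F4, Z being the thermodynamic geometry of a nine-membered enone. Corey–Bakshi–Shibata reduction with the (S)-oxazaborolidine and catecholborane (toluene, −40 °C) delivers hydride under catalyst control, with the alkenyl carbon C4 as the large group, to give the 5R alcohol 15.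

Step 7. What may go wrong: β-elimination across C13–C8 with loss of the vinylogous carboxylate while the acid is activated, decarboxylative fragmentation of the β-oxygenated acid, or opening of the epoxide by the free acid on standing. Fallback (sets out from 6 and 9, returns at 14; the helper carbon is removed before the fragments are joined): methanolysis of 6 (MeOH, Et3N) and O-methylation of the freed enol (TMSCHN2) give the methyl ester methyl enol ether F5. Me3SnOH (1,2-dichloroethane, 80 °C) cleaves only the carboxylic ester to give the carboxylic acid F6. Hunsdiecker-type iododecarboxylation (PhI(OAc)2, I2, hν) gives the primary iodide F7, which is used at once. A samarium Barbier reaction of F7 with kobusone 9 (SmI2, cat. NiI2, THF, 0 °C → rt) forms the C13–C8 bond, and the samarium alkoxide then displaces methoxide from C3' by addition–elimination to give 14 directly.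

**Further compounds**

F1 | step 6 | alkylidene triketone, 2-(3-methylbutylidene)-4,4,6,6-tetramethylcyclohexane-1,3,5-trione | CC(C)CC=C1C(=O)C(C)(C)C(=O)C(C)(C)C1=O
F2 | step 8 | 4(12)-methylene 5R-alcohol (exocyclic isomer of 15) | C=C1CC[C@@H]2[C@H](CC2(C)C)[C@]2(CC[C@H]1O)C[C@@H](CC(C)C)C1=C(O2)C(C)(C)C(=O)C(C)(C)C1=O
F3 | step 8 | 4(12)-methylene 5-ketone | C=C1CC[C@@H]2[C@H](CC2(C)C)[C@]2(CCC1=O)C[C@@H](CC(C)C)C1=C(O2)C(C)(C)C(=O)C(C)(C)C1=O
F4 | step 8 | (3Z)-3-en-5-one | C/C1=C/C[C@@H]2[C@H](CC2(C)C)[C@]2(CCC1=O)C[C@@H](CC(C)C)C1=C(O2)C(C)(C)C(=O)C(C)(C)C1=O
F5 | step 7 | methyl ester methyl enol ether, methyl (3R)-3-(2-methoxy-3,3,5,5-tetramethyl-4,6-dioxocyclohex-1-en-1-yl)-5-methylhexanoate | COC(=O)C[C@@H](CC(C)C)C1=C(OC)C(C)(C)C(=O)C(C)(C)C1=O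
F6 | step 7 | carboxylic acid, (3R)-3-(2-methoxy-3,3,5,5-tetramethyl-4,6-dioxocyclohex-1-en-1-yl)-5-methylhexanoic acid | OC(=O)C[C@@H](CC(C)C)C1=C(OC)C(C)(C)C(=O)C(C)(C)C1=O
F7 | step 7 | primary iodide, 2-[(2S)-1-iodo-4-methylpentan-2-yl]-3-methoxy-4,4,6,6-tetramethylcyclohex-2-ene-1,5-dione | IC[C@@H](CC(C)C)C1=C(OC)C(C)(C)C(=O)C(C)(C)C1=O
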